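The route rests on one disconnection: the C3–O bond of the catechol, which traces the target back to dihydroconiferyl stearate. A di-tert-butylsilanol hung on O4 brings palladium to C3–H, the only hydrogen ortho to O4 on the benzene ring because C5 already carries the methoxy group. In one operation the key step forges the C3–O bond and ties O3 and O4 together through silicon as a five-membered 1,3,2-dioxasilole fused to the arene. Its precursor is the stearate ester of dihydroconiferyl alcohol whose phenol oxygen bears the tBu2Si(OH) group; the ester is installed first by a lipase, and fluoride finally releases the catechol.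

Key step: step 3

Remark: ring atoms are labelled as in the target throughout (C1 carries the propyl chain, C3 and C4 the catechol oxygens O3 and O4, C5 the methoxy group), also where a systematic name numbers the ring differently. The target has no stereocentre. The oxygen that ends up on C3 is taken to come from an acetate of PhI(OAc)2, the silanol oxygen leaving in acetic acid.

Step 1
Reactants: 1 dihydroconiferyl alcohol [4-(3-hydroxypropyl)-2-methoxyphenol]; 2 vinyl stearate (ethenyl octadecanoate)
Product: 3 dihydroconiferyl stearate [3-(4-hydroxy-3-methoxyphenyl)propyl octadecanoate]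
Conditions: immobilized Candida antarctica lipase B, vinyl stearate (1.5 equiv), t-BuOMe, 45 °C
Reagents that add atoms: vinyl stearate (compound 2), CCCCCCCCCCCCCCCCCC(=O)OC=C
Why: Lipase-catalysed irreversible transesterification with an enol ester, in which the acyl-enzyme is intercepted by the primary aliphatic hydroxyl but not by the phenol, and the vinyl alcohol released tautomerizes to acetaldehyde so that the acylation cannot reverse.

Step 2
Reactants: 3 dihydroconiferyl stearate; 4 di-tert-butylsilyl bis(trifluoromethanesulfonate)
Product: 6 3-{4-[di-tert-butyl(hydroxy)silyloxy]-3-methoxyphenyl}propyl stearate, via silyl triflate 5 (not isolated)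
Conditions: 4 (1.5 equiv), 2,6-lutidine, CH2Cl2, 0 °C, slow addition of 3; then aq. NaHCO3, 0 °C to rt
Reagents that add atoms: di-tert-butylsilyl bis(trifluoromethanesulfonate) (compound 4), CC(C)(C)[Si](OS(=O)(=O)C(F)(F)F)(OS(=O)(=O)C(F)(F)F)C(C)(C)C; water, O
Why: O-silylation of a phenol by a silyl triflate under a hindered pyridine base followed by hydrolysis of the remaining Si–OTf bond, where the two tert-butyl groups and the flanking methoxy group should slow a second aryloxide substitution at silicon and keep the resulting hindered silanol from condensing to a disiloxane.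

Step 3
Reactants: 6 3-{4-[di-tert-butyl(hydroxy)silyloxy]-3-methoxyphenyl}propyl stearate
Product: 9 3-(2,2-di-tert-butyl-7-methoxy-1,3,2-benzodioxasilol-5-yl)propyl stearate, via ortho-acetate 7 (not isolated), via silyl acetate 8 (not isolated)
Conditions: Pd(OPiv)2 (5 mol %), PhI(OAc)2 (2 equiv), PhMe, 100 °C
Reagents that add atoms: (diacetoxyiodo)benzene, PhI(OAc)2, CC(=O)OI(OC(C)=O)c1ccccc1
Why: The silanol oxygen of 6 binds the divalent palladium carboxylate and delivers it to C3–H by carboxylate-assisted concerted metalation–deprotonation, giving a six-membered palladacycle (Pd, O, Si, O4, C4, C3). PhI(OAc)2 oxidizes this palladacycle to a tetravalent palladium aryl acetate, and C–O reductive elimination forms the C3–O bond of ortho-acetate 7 and returns divalent palladium. Under the acetic acid produced, the acetyl group shifts from O3 to the silanol oxygen (8) and the freed O3 attacks silicon and expels acetic acid, so the five-membered ring C3–O3–Si–O4–C4 closes by intramolecular substitution at silicon (5-exo mode), the oxygen on C3 being the one supplied by the oxidant. The closest known reaction type is the palladium-carboxylate-catalysed, PhI(OAc)2-mediated ortho C–H oxygenation of aryloxy(di-tert-butyl)silanols to silicon-tethered catechols, applied here to a guaiacol-type ring. No stereocenter is created. The step needs site selectivity among the three arene C–H bonds and chemoselectivity against the ester and the benzylic CH2: the first is secured because O4 has a single ortho hydrogen (C5 is blocked by methoxy, and C2–H and C6–H cannot be reached through a six-membered chelate), the second because the neutral oxidant leaves saturated esters and undirected C–H bonds alone.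

Step 4
Reactants: 9 3-(2,2-di-tert-butyl-7-methoxy-1,3,2-benzodioxasilol-5-yl)propyl stearate
Product: 10 3-(3,4-dihydroxy-5-methoxyphenyl)propyl stearate
Conditions: HF·pyridine, pyridine, THF, 0 °C to rt, Ar; pH 7 phosphate buffer work-up
Reagents that add atoms: none
Why: Fluoride-driven desilylation, in which formation of two strong Si–F bonds cleaves both aryl O–Si bonds of the strained five-membered silylene under buffered acidic conditions that neither hydrolyse nor transesterify the alkyl stearate and never expose the catechol as its oxidation-prone anion.

Compound list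
1 | dihydroconiferyl alcohol, 4-(3-hydroxypropyl)-2-methoxyphenol | COc1cc(CCCO)ccc1O | starting material
2 | vinyl stearate, ethenyl octadecanoate | CCCCCCCCCCCCCCCCCC(=O)OC=C | starting material
3 | dihydroconiferyl stearate, 3-(4-hydroxy-3-methoxyphenyl)propyl octadecanoate | CCCCCCCCCCCCCCCCCC(=O)OCCCc1ccc(O)c(OC)c1 | intermediate
4 | di-tert-butylsilyl bis(trifluoromethanesulfonate) | CC(C)(C)[Si](OS(=O)(=O)C(F)(F)F)(OS(=O)(=O)C(F)(F)F)C(C)(C)C | starting material
5 | 3-{4-[di-tert-butyl(trifluoromethanesulfonyloxy)silyloxy]-3-methoxyphenyl}propyl stearate (silyl triflate) | CCCCCCCCCCCCCCCCCC(=O)OCCCc1ccc(O[Si](OS(=O)(=O)C(F)(F)F)(C(C)(C)C)C(C)(C)C)c(OC)c1 | intermediate (not isolated)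
6 | 3-{4-[di-tert-butyl(hydroxy)silyloxy]-3-methoxyphenyl}propyl stearate (key-step precursor) | CCCCCCCCCCCCCCCCCC(=O)OCCCc1ccc(O[Si](O)(C(C)(C)C)C(C)(C)C)c(OC)c1 | intermediate
7 | 3-{3-acetoxy-4-[di-tert-butyl(hydroxy)silyloxy]-5-methoxyphenyl}propyl stearate (ortho-acetate) | CCCCCCCCCCCCCCCCCC(=O)OCCCc1cc(OC(C)=O)c(O[Si](O)(C(C)(C)C)C(C)(C)C)c(OC)c1 | intermediate (not isolated)
8 | 3-{4-[acetoxy(di-tert-butyl)silyloxy]-3-hydroxy-5-methoxyphenyl}propyl stearate (silyl acetate) | CCCCCCCCCCCCCCCCCC(=O)OCCCc1cc(O)c(O[Si](OC(C)=O)(C(C)(C)C)C(C)(C)C)c(OC)c1 | intermediate (not isolated)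
9 | 3-(2,2-di-tert-butyl-7-methoxy-1,3,2-benzodioxasilol-5-yl)propyl stearate (key-step product) | CCCCCCCCCCCCCCCCCC(=O)OCCCc1cc2O[Si](C(C)(C)C)(C(C)(C)C)Oc2c(OC)c1 | intermediate
10 | 3-(3,4-dihydroxy-5-methoxyphenyl)propyl stearate | CCCCCCCCCCCCCCCCCC(=O)OCCCc1cc(O)c(O)c(OC)c1 | target

Total step count: 4
Longest linear sequence: 4 steps (1 → 3 → 6 → 9 → 10)

Steps most likely to fail

Step 3 (key step). Cyclopalladation at C3–H may be slow because the silanol is crowded by the neighbouring C5 methoxy group, which can also hold the metal in an unproductive O,O-chelate. At 100 °C the acetic acid formed may then protodesilylate the aryl silyl ether, or the trivalent iodine oxidant may attack the electron-rich ring without direction. The fallback sets out from 3 and rejoins the route at 10, with no silicon chemistry. Magnesium-mediated ortho-formylation of the free phenol (MgCl2, Et3N, paraformaldehyde, THF, reflux) can only reach the open ortho carbon C3 and should give 3-(3-formyl-4-hydroxy-5-methoxyphenyl)propyl stearate F1. Dakin oxidation of this salicylaldehyde (H2O2, catalytic (PhSe)2, CH2Cl2) should give the aryl formate 3-[3-(formyloxy)-4-hydroxy-5-methoxyphenyl]propyl stearate F2. Its formate should be hydrolysed by aqueous NaHCO3/THF under argon far faster than the alkyl stearate, giving 10.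

Step 2. A second phenol molecule may displace the remaining triflate and give a bis(aryloxy)silane, or adventitious moisture may consume the bistriflate before it meets the hindered ortho-methoxy phenol, so that 3 is returned. The fallback sets out from 3 and rejoins at 6, using a monofunctional silicon electrophile that cannot substitute twice. Di-tert-butylchlorosilane (tBu2SiHCl, imidazole, DMF) should give the hydrosilane 3-{4-[(di-tert-butylsilyl)oxy]-3-methoxyphenyl}propyl stearate F3. Bromination of the Si–H bond with N-bromosuccinimide (CH2Cl2, 0 °C), expected to outpace ring bromination, should give the bromosilane 3-{4-[bromo(di-tert-butyl)silyloxy]-3-methoxyphenyl}propyl stearate F4. This is not isolated but hydrolysed with aqueous NaHCO3 to the silanol 6.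

Step 4. Silicon removal may stop after opening of only one Si–O bond. If more basic fluoride is then needed, acyl scrambling at the stearate and air oxidation of the catecholate to an ortho-quinone may occur during work-up and chromatography. The fallback sets out from 9 and rejoins at 10. The catechol is released and capped in the same flask (Bu4NF/AcOH, THF, then Ac2O, pyridine) to give the air-stable 3-(3,4-diacetoxy-5-methoxyphenyl)propyl stearate F5, which can be purified without precautions. Chemoselective hydrazinolysis of the two aryl acetates (hydrazine acetate, DMF, rt, argon), which are far more electrophilic than the alkyl stearate, should then free 10 under near-neutral conditions.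

Further compounds
F1 | step 3 | 3-(3-formyl-4-hydroxy-5-methoxyphenyl)propyl stearate | CCCCCCCCCCCCCCCCCC(=O)OCCCc1cc(C=O)c(O)c(OC)c1
F2 | step 3 | 3-[3-(formyloxy)-4-hydroxy-5-methoxyphenyl]propyl stearate | CCCCCCCCCCCCCCCCCC(=O)OCCCc1cc(OC=O)c(O)c(OC)c1
F3 | step 2 | 3-{4-[(di-tert-butylsilyl)oxy]-3-methoxyphenyl}propyl stearate | CCCCCCCCCCCCCCCCCC(=O)OCCCc1ccc(O[SiH](C(C)(C)C)C(C)(C)C)c(OC)c1
F4 | step 2 | 3-{4-[bromo(di-tert-butyl)silyloxy]-3-methoxyphenyl}propyl stearate | CCCCCCCCCCCCCCCCCC(=O)OCCCc1ccc(O[Si](Br)(C(C)(C)C)C(C)(C)C)c(OC)c1
F5 | step 4 | 3-(3,4-diacetoxy-5-methoxyphenyl)propyl stearate | CCCCCCCCCCCCCCCCCC(=O)OCCCc1cc(OC(C)=O)c(OC(C)=O)c(OC)c1
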